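No rate constant stands in the problem, so the one constant I need has to come from the earlier readings.

| flask | starting material | solid reagent | initiator | remark | time |
|---|---|---|---|---|---|
| violet | 0.33 M | 0.99 M | 13 mM | run made earlier |  |
| ochre | 0.33 M | 0.99 M | 52 mM | run made earlier |  |
| amber | 0.49 M | 0.99 M | 26 mM | run made earlier |  |
| flask | 0.33 M | 0.990 M | 26 mM |  | 5.0 d |

- violet (time / d: target / %, idle adduct / %): 0.250: 0, 0; 0.333: 1, 2; 0.500: 4, 1; 0.833: 2, 2; 1.25: 10, 6; 2.08: 17, 3; 3.00: 24, 3
- ochre (time / d: target / %, idle adduct / %): 0.250: 3, 5; 0.333: 4, 0; 0.500: 7, 8; 0.833: 8, 8; 1.25: 12, 10; 2.08: 25, 3; 3.00: 29, 3
- amber (time / d: target / %, idle adduct / %): 0.625: 4, 0; 1.25: 9, 1; 1.67: 12, 6; 2.50: 20, 5; 3.00: 19, 0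

(standard deviation of a reading: 2 percentage points)

- percent here means starting material units held: one idle adduct counts as two
- what is said of target includes idle adduct
- solid reagent is a solid; its amount is given per volume of the solution
- at the start none of the solid reagent is in solution
- in an amount of target, one idle adduct counts as one target

- target and idle adduct together at 5.0 d, in percent of the starting material charged
- the change that raises the amount of target and idle adduct together at 5.0 d, in percent of the starting material charged most ("none" if none brings more than 2 percentage points) (maple / birch / none)
- amount of target and idle adduct together at 5.0 d, in percent of the starting material charged, after birch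

- maple: doubling the dissolution coefficient of the solid reagent, all else as stated
- birch: doubling the solubility of the solid reagent, all else as stated

The target column already counts idle adduct, so I read that column by itself. In the first instants little shows: at 0.250 d violet reads 0 % and ochre 3 %, against a scatter of 2 percentage points. In the middle, percentages mislead, so I turn them into molarity. At 1.25 d ochre, charged with 0.33 M, holds 0.0396 M of target. Amber, charged with 0.49 M, holds 0.0441 M, a gap smaller than the scatter of one reading, but amber also has 26 mM of initiator against ochre's 52 mM, so this pair does not isolate the charge. At the end amber reads 20 % at 2.50 d and 19 % at 3.00 d, a difference smaller than the scatter, so this pair cannot tell a level from a slow rise.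

The mean of those two readings times amber's charge is 0.0955 M. I call this the molar ceiling: the concentration of target at which I assume a run levels off, an estimate in moles per litre instead of percent. Ochre's last reading gives 0.0957 M independently. Amber has the flask's initiator, 26 mM, so I divide the ceiling by the flask's 0.33 M and commit to 29.0 %. That leaves 71.1 % of the charge in forms the readings do not show. The runs share one reagent charge, 0.990 M, so they cannot separate maple from birch.

The forecast differs from my figure: it says 38 % (32 % to 45 %), reached by “then a slowing 5%/d”, names birch as best, and gives 54 % after it.

The flask gives 28.4 %. The best change is birch, gaining 8.3 points against 5.8 points for maple, and reaching 36.7 %.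

    2 initiating radical → ended chains B (k = 2.00 × 10⁶ /M/s)
    starting material + target ⇌ idle adduct, settled at all times (K = 6.30 /M)
    2 starting material → homo dimer (k = 0.120 /M/h)
    2 chain carrier → ended chains A (k = 1.30 × 10⁸ /M/s)
    initiator → 2 initiating radical (k = 0.0130 /h)
    starting material + initiating radical → chain carrier (k = 5.80 × 10⁵ /M/h)
    solid reagent ⇌ partner, rate k7*(cs7 - [partner]) while solid is left; crystals form when [partner] > cs7 (solubility = 0.180 M, k = 0.0310 /h)
    partner + chain carrier → target + initiating radical (k = 1.00 × 10⁶ /M/h)

The neighbouring flask is charged with 1.3 M of starting material, all else as in the recipe. The ceiling gives 7.35 % for it at 5.0 d, and it holds 8.63 %, which is 0.112 M of target against 0.0937 M in the flask. Its charge is 3.94 times the flask's, yet its target is 1.20 times as much. Starting material is its limiting reagent, down to 0.11 %, and homo dimer holds 89.1 %.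

The numbers in the tables were generated by integration for an exercise; scatter was added.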